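**Plan**
1. Retrosynthesis: take off the three silyl ethers; cut C9–C10 (ring B) and return C4 from C5 to C10 by reversing a 1,2-shift (ring A), which unfolds the decalin to a (1,2,2-trimethylcyclopentyl)carbinol; cut C6–C7 into a cyclopentyl methyl ketone and an aryl allylic bromide.
2. Enabling feature: in ring A the hydrogen-bearing fusion carbon C5 lies between the gem-dimethyl carbon C4 and the methyl-bearing quaternary carbon C10. A cation at C5 beside a cyclopentane in which C10 and C4 are bonded is therefore one shift away from the tertiary C10 cation of ring A, and the C8=C9 alkene can trap that cation to close ring B.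
3. Forward: (1S,3R)-camphoric acid gives the cyclopentyl methyl ketone (steps 1–4); methyl 2,3,4-trihydroxybenzoate gives the aryl (E)-allylic bromide (steps 5–8); enolate union (9); CBS reduction (10); ring expansion of the cyclopentane to ring A with closure of ring B in the same operation (11); desilylation (12).
4. Stereochemistry: the quaternary carbon of camphoric acid becomes C10 and the CBS-made carbinol carbon becomes C5, both by inversion in an antiperiplanar relay; the E alkene sets C9 through a chair closure.

Key step: step 11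

Remark: drimane numbering is used (ring A = C1–C5, C10; ring B = C5–C10; C11 = benzylic CH2; C12 = methyl on C8). (1S,3R)-(−)-Camphoric acid, methyl 2,3,4-trihydroxybenzoate and 2-methylbut-3-en-2-ol are taken as commercial.

Step 1
Reactants: 1 (1S,3R)-camphoric acid
Product: 2 (1S,3R)-3-(methoxycarbonyl)-1,2,2-trimethylcyclopentane-1-carboxylic acid
Conditions: MeOH, H2SO4 (cat.), reflux
Reagents that add atoms: methanol, CO
Why: Fischer esterification, in which the secondary carboxyl group reacts far faster than the neopentyl-type tertiary one next to the gem-dimethyl carbon, so the mono-ester should form selectively and no stereocentre is touched.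

Step 2
Reactants: 2 (1S,3R)-3-(methoxycarbonyl)-1,2,2-trimethylcyclopentane-1-carboxylic acid
Product: 4 methyl (1R,3S)-3-acetyl-2,2,3-trimethylcyclopentane-1-carboxylate, via acid chloride 3 (not isolated)
Conditions: (COCl)2, DMF (cat.), CH2Cl2, 0 °C to rt, evaporate; then Me2CuLi (made from CuI and 2 MeLi), Et2O, −78 °C
Reagents that add atoms: lithium dimethylcuprate, [Li+].C[Cu-]C
Why: Acid chloride formation followed by Gilman ketone synthesis, in which the cuprate substitutes the acyl chloride once and leaves the methyl ester and the quaternary stereocentre alone.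

Step 3
Reactants: 4 methyl (1R,3S)-3-acetyl-2,2,3-trimethylcyclopentane-1-carboxylate
Product: 5 (1R,3S)-3-acetyl-2,2,3-trimethylcyclopentane-1-carboxylic acid
Conditions: LiOH, THF/MeOH/H2O, 50 °C; then dilute aq. HCl to pH 2
Reagents that add atoms: lithium hydroxide, [Li+].[OH-]
Why: Saponification of the secondary methyl ester; epimerisation next to the carboxyl group would not matter because that centre becomes a CH2 group in step 4.

Step 4
Reactants: 5 (1R,3S)-3-acetyl-2,2,3-trimethylcyclopentane-1-carboxylic acid
Product: 6 1-[(1S)-1,2,2-trimethylcyclopentyl]ethan-1-one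
Conditions: 9-mesityl-10-phenylacridinium tetrafluoroborate (5 mol %), PhSSPh (10 mol %), iPr2NEt (20 mol %), CF3CH2OH, 450 nm LEDs, rt
Reagents that add atoms: none
Why: Photoredox hydrodecarboxylation, in which the carboxylate is oxidised by the excited acridinium, loses CO2 and the secondary radical takes hydrogen from thiophenol, leaving the ketone and the quaternary stereocentre untouched.

Step 5
Reactants: 7 methyl 2,3,4-trihydroxybenzoate; 8 2-methylbut-3-en-2-ol
Product: 9 methyl 2,3,4-trihydroxy-5-(3-methylbut-2-en-1-yl)benzoate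
Conditions: BF3·OEt2 (0.3 equiv), 1,4-dioxane, rt
Reagents that add atoms: none
Why: Friedel–Crafts allylation by the dimethylallyl cation formed from the tertiary allylic alcohol, directed to C5 because it is the only free position ortho and para to hydroxyl groups, whereas C6 is ortho to the ester.

Step 6
Reactants: 9 methyl 2,3,4-trihydroxy-5-(3-methylbut-2-en-1-yl)benzoate
Product: 10 methyl 2,3,4-tris(tert-butyldimethylsilyloxy)-5-(3-methylbut-2-en-1-yl)benzoate
Conditions: TBSOTf (3.6 equiv), 2,6-lutidine, CH2Cl2, 0 °C to rt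
Reagents that add atoms: tert-butyldimethylsilyl trifluoromethanesulfonate, CC(C)(C)[Si](C)(C)OS(=O)(=O)C(F)(F)F
Why: Silyl ether formation with the silyl triflate, reactive enough to cap the hydrogen-bonded and crowded hydroxyl groups, giving ethers that tolerate the enolate, borane and cationic steps and are poor donors towards a cation.

Step 7
Reactants: 10 methyl 2,3,4-tris(tert-butyldimethylsilyloxy)-5-(3-methylbut-2-en-1-yl)benzoate
Product: 11 methyl 2,3,4-tris(tert-butyldimethylsilyloxy)-5-[(2E)-4-hydroxy-3-methylbut-2-en-1-yl]benzoate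
Conditions: SeO2 (0.3 equiv), t-BuOOH (2 equiv, in decane), CH2Cl2, rt
Reagents that add atoms: selenium dioxide, O=[Se]=O (passes the oxygen on); tert-butyl hydroperoxide, CC(C)(C)OO (terminal oxidant)
Why: Riley allylic oxidation (ene reaction then [2,3]-sigmatropic shift), which by its known preference attacks the (E)-methyl group on the more substituted alkene carbon and so fixes the E geometry of the future C8=C9 alkene.

Step 8
Reactants: 11 methyl 2,3,4-tris(tert-butyldimethylsilyloxy)-5-[(2E)-4-hydroxy-3-methylbut-2-en-1-yl]benzoate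
Product: 12 methyl 5-[(2E)-4-bromo-3-methylbut-2-en-1-yl]-2,3,4-tris(tert-butyldimethylsilyloxy)benzoate
Conditions: CBr4, PPh3, CH2Cl2, 0 °C
Reagents that add atoms: carbon tetrabromide, BrC(Br)(Br)Br
Why: Appel reaction, a neutral SN2 bromination of the primary allylic alcohol that keeps the alkene geometry and the aryl silyl ethers.

Step 9
Reactants: 6 1-[(1S)-1,2,2-trimethylcyclopentyl]ethan-1-one; 12 methyl 5-[(2E)-4-bromo-3-methylbut-2-en-1-yl]-2,3,4-tris(tert-butyldimethylsilyloxy)benzoate
Product: 14 methyl 2,3,4-tris(tert-butyldimethylsilyloxy)-5-{(2E)-3-methyl-6-oxo-6-[(1S)-1,2,2-trimethylcyclopentyl]hex-2-en-1-yl}benzoate, via lithium enolate 13 (not isolated)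
Conditions: 6 (1.1 equiv), LiN(iPr)2, THF, −78 °C; then 12, DMPU, −78 to −40 °C
Reagents that add atoms: none
Why: Alkylation of a lithium enolate, which can form only on the methyl side of 6 because the other α-carbon is quaternary, by SN2 attack on the primary allylic bromide to make the C6–C7 bond without touching the E alkene.

Step 10
Reactants: 14 methyl 2,3,4-tris(tert-butyldimethylsilyloxy)-5-{(2E)-3-methyl-6-oxo-6-[(1S)-1,2,2-trimethylcyclopentyl]hex-2-en-1-yl}benzoate
Product: 15 methyl 2,3,4-tris(tert-butyldimethylsilyloxy)-5-{(2E,6S)-6-hydroxy-3-methyl-6-[(1S)-1,2,2-trimethylcyclopentyl]hex-2-en-1-yl}benzoate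
Conditions: (R)-2-methyl-CBS-oxazaborolidine (0.5 equiv), catecholborane (1.8 equiv), toluene, −40 to −20 °C; then MeOH, pH 7 buffer
Reagents that add atoms: none
Why: Corey–Bakshi–Shibata reduction, in which the (R)-oxazaborolidine binds the ketone with the quaternary cyclopentyl group as the large substituent and delivers hydride to the face that gives the (S)-carbinol (the future C5); any (R)-epimer is a diastereomer and should be removable by chromatography.

Step 11
Reactants: 15 methyl 2,3,4-tris(tert-butyldimethylsilyloxy)-5-{(2E,6S)-6-hydroxy-3-methyl-6-[(1S)-1,2,2-trimethylcyclopentyl]hex-2-en-1-yl}benzoate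
Product: 17 methyl 2,3,4-tris(tert-butyldimethylsilyloxy)-5-{[(1S,4aS,8aS)-2,5,5,8a-tetramethyl-1,4,4a,5,6,7,8,8a-octahydronaphthalen-1-yl]methyl}benzoate, via triflate 16 (not isolated)
Conditions: Tf2O (1.2 equiv), 2,6-di-tert-butyl-4-methylpyridine (3 equiv), CH2Cl2, −78 °C, then warm slowly to 0 °C
Reagents that add atoms: none
Why: Proposed new method: O-triflation should make the neopentylic C5–O bond ionise with participation of the antiperiplanar, electron-rich C10–C4 bond, so that the CMe2 carbon shifts from C10 to C5 (Wagner–Meerwein expansion of the cyclopentane to ring A) and leaves a tertiary cyclohexyl cation at C10; the C8=C9 alkene then traps this cation by 6-endo-trig cation–olefin closure of ring B through a chair, and the C8 cation loses its axial C7 proton to the hindered pyridine. The closest known reaction types are the cuprenyl-to-chamigrenyl ring expansion of (1,2,2-trimethylcyclopentyl)carbinyl cations and the acid-mediated cyclisation of monocyclofarnesyl cations to trans-fused drim-7-enes, here run in sequence from one ionisation. C5 is set by inversion at the carbinol carbon (migration anti to the leaving group), C10 by attack of C9 anti to the departing C4 (in the (6S,1S) diastereomer the tether already lies on that side, and a free cation would follow the same chair preference for the trans-decalin), and C9 by the E alkene, which places the arylmethyl group equatorial. The step needs C4 to migrate in preference to the ring CH2 or the methyl group, which its tertiary character and the relief of ring strain and of the vicinal quaternary congestion should secure. It needs ring B to close before a hydride shift or proton loss at C10, which the six-membered chair array should secure, and proton loss towards C7, which the antiperiplanar axial C7–H favours. The ester-deactivated, silyl-shielded arene and the buffered, non-protic medium should keep the arene and the alkene out of competing cationic pathways.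

Step 12
Reactants: 17 methyl 2,3,4-tris(tert-butyldimethylsilyloxy)-5-{[(1S,4aS,8aS)-2,5,5,8a-tetramethyl-1,4,4a,5,6,7,8,8a-octahydronaphthalen-1-yl]methyl}benzoate
Product: 18 methyl 2,3,4-trihydroxy-5-{[(1S,4aS,8aS)-2,5,5,8a-tetramethyl-1,4,4a,5,6,7,8,8a-octahydronaphthalen-1-yl]methyl}benzoate (CNP0185238.1)
Conditions: Bu4NF (3.5 equiv), AcOH (3.5 equiv), THF, 0 °C, under argon
Reagents that add atoms: none
Why: Fluoride cleavage of the three aryl silyl ethers under acetic acid buffering, which should avoid both air oxidation of the pyrogallol phenoxide and acid-induced chroman formation onto the C7=C8 alkene; no stereocentre is affected.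

**Compound list**
1 | (1S,3R)-camphoric acid | C[C@]1(C(=O)O)CC[C@@H](C(=O)O)C1(C)C | starting material
2 | (1S,3R)-3-(methoxycarbonyl)-1,2,2-trimethylcyclopentane-1-carboxylic acid | C[C@]1(C(=O)O)CC[C@@H](C(=O)OC)C1(C)C | intermediate
3 | methyl (1R,3S)-3-(chlorocarbonyl)-2,2,3-trimethylcyclopentane-1-carboxylate | C[C@]1(C(=O)Cl)CC[C@@H](C(=O)OC)C1(C)C | intermediate
4 | methyl (1R,3S)-3-acetyl-2,2,3-trimethylcyclopentane-1-carboxylate | C[C@]1(C(C)=O)CC[C@@H](C(=O)OC)C1(C)C | intermediate
5 | (1R,3S)-3-acetyl-2,2,3-trimethylcyclopentane-1-carboxylic acid | C[C@]1(C(C)=O)CC[C@@H](C(=O)O)C1(C)C | intermediate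
6 | 1-[(1S)-1,2,2-trimethylcyclopentyl]ethan-1-one | C[C@]1(C(C)=O)CCCC1(C)C | intermediate
7 | methyl 2,3,4-trihydroxybenzoate | COC(=O)c1ccc(O)c(O)c1O | starting material
8 | 2-methylbut-3-en-2-ol | CC(C)(O)C=C | starting material
9 | methyl 2,3,4-trihydroxy-5-(3-methylbut-2-en-1-yl)benzoate | COC(=O)c1cc(CC=C(C)C)c(O)c(O)c1O | intermediate
10 | methyl 2,3,4-tris(tert-butyldimethylsilyloxy)-5-(3-methylbut-2-en-1-yl)benzoate | COC(=O)c1cc(CC=C(C)C)c(O[Si](C)(C)C(C)(C)C)c(O[Si](C)(C)C(C)(C)C)c1O[Si](C)(C)C(C)(C)C | intermediate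
11 | methyl 2,3,4-tris(tert-butyldimethylsilyloxy)-5-[(2E)-4-hydroxy-3-methylbut-2-en-1-yl]benzoate | COC(=O)c1cc(C/C=C(\C)CO)c(O[Si](C)(C)C(C)(C)C)c(O[Si](C)(C)C(C)(C)C)c1O[Si](C)(C)C(C)(C)C | intermediate
12 | methyl 5-[(2E)-4-bromo-3-methylbut-2-en-1-yl]-2,3,4-tris(tert-butyldimethylsilyloxy)benzoate | COC(=O)c1cc(C/C=C(\C)CBr)c(O[Si](C)(C)C(C)(C)C)c(O[Si](C)(C)C(C)(C)C)c1O[Si](C)(C)C(C)(C)C | intermediate
13 | lithium enolate of 6 | C[C@]1(C(=C)[O-])CCCC1(C)C.[Li+] | intermediate
14 | methyl 2,3,4-tris(tert-butyldimethylsilyloxy)-5-{(2E)-3-methyl-6-oxo-6-[(1S)-1,2,2-trimethylcyclopentyl]hex-2-en-1-yl}benzoate | C[C@]1(C(=O)CC/C(C)=C/Cc2cc(C(=O)OC)c(O[Si](C)(C)C(C)(C)C)c(O[Si](C)(C)C(C)(C)C)c2O[Si](C)(C)C(C)(C)C)CCCC1(C)C | intermediate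
15 | methyl 2,3,4-tris(tert-butyldimethylsilyloxy)-5-{(2E,6S)-6-hydroxy-3-methyl-6-[(1S)-1,2,2-trimethylcyclopentyl]hex-2-en-1-yl}benzoate | C[C@]1([C@@H](O)CC/C(C)=C/Cc2cc(C(=O)OC)c(O[Si](C)(C)C(C)(C)C)c(O[Si](C)(C)C(C)(C)C)c2O[Si](C)(C)C(C)(C)C)CCCC1(C)C | intermediate
16 | (6S)-trifluoromethanesulfonate of 15 | C[C@]1([C@@H](OS(=O)(=O)C(F)(F)F)CC/C(C)=C/Cc2cc(C(=O)OC)c(O[Si](C)(C)C(C)(C)C)c(O[Si](C)(C)C(C)(C)C)c2O[Si](C)(C)C(C)(C)C)CCCC1(C)C | intermediate
17 | methyl 2,3,4-tris(tert-butyldimethylsilyloxy)-5-{[(1S,4aS,8aS)-2,5,5,8a-tetramethyl-1,4,4a,5,6,7,8,8a-octahydronaphthalen-1-yl]methyl}benzoate | COC(=O)c1cc(C[C@H]2C(C)=CC[C@H]3C(C)(C)CCC[C@]23C)c(O[Si](C)(C)C(C)(C)C)c(O[Si](C)(C)C(C)(C)C)c1O[Si](C)(C)C(C)(C)C | intermediate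
18 | methyl 2,3,4-trihydroxy-5-{[(1S,4aS,8aS)-2,5,5,8a-tetramethyl-1,4,4a,5,6,7,8,8a-octahydronaphthalen-1-yl]methyl}benzoate | COC(=O)c1cc(C[C@H]2C(C)=CC[C@H]3C(C)(C)CCC[C@]23C)c(O)c(O)c1O | target

**Count and risks**
Total steps: 12. Longest linear sequence: 8 steps (steps 1–4 or 5–8, then 9–12).

Steps most likely to fail:

1. Step 11 (proposed method). The ionisation may send the ring CH2 or the methyl group to C5 instead of C4. The C10 cation may live long enough to shift hydride or lose a proton before ring B closes. The final proton may leave towards C12 or C9 instead of C7. Fallback with known chemistry, in which ring A is made in its final size by a proton-initiated polyene cyclisation: it sets out from bromide 12. Geranyl phenyl sulfone (CC(C)=CCC/C(C)=C/CS(=O)(=O)c1ccccc1) is deprotonated with n-BuLi in THF at −78 °C to lithiated geranyl phenyl sulfone F1, which is alkylated by 12 to give the sulfone adduct F2. Reductive desulfonylation with Na(Hg) and Na2HPO4 in MeOH at −20 °C should give the (2E,6E)-farnesyl arene F3. Cyclisation of F3 with the Lewis-acid-assisted chiral Brønsted acid made from SnCl4 and an (R)-binaphthol mono-ether (toluene, −78 °C; ligand enantiomer chosen for the 5S,10S series) should close rings A and B and come back to the route at 17.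

2. Step 5. The allyl cation may alkylate oxygen or alkylate twice, and the prenyl group may close onto the 4-hydroxyl group to a chroman under the Lewis acid. Fallback by cross-coupling instead of electrophilic substitution: it sets out from 7. Bromination with NBS in MeCN at 0 °C should give methyl 5-bromo-2,3,4-trihydroxybenzoate F4. Silylation as in step 6 gives its tris-silyl ether F5. Suzuki–Miyaura coupling of F5 with 3-methylbut-2-en-1-ylboronic acid pinacol ester (Pd(OAc)2, a bulky di-tert-butyl biarylphosphine chosen for linear selectivity, K3PO4, THF/H2O) comes back to the route at 10.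

3. Step 10. The reduction of the neopentylic ketone may be slow, the facial selectivity of the catalyst may be eroded by the neighbouring quaternary centre, and the borane may add to the alkene. Fallback by separation instead of asymmetric induction: it sets out from 14. Unselective reduction with NaBH4 in EtOH/THF at 0 °C gives 15 together with the (6R)-epimer F6. Because the ring stereocentre is fixed, the two are diastereomers and are separated by chromatography, which comes back to the route at 15. F6 is returned to 14 by Dess–Martin oxidation for another pass.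

**Further compounds**
F1 | step 11 | lithiated geranyl phenyl sulfone | CC(C)=CCC/C(C)=C/[CH-]S(=O)(=O)c1ccccc1.[Li+]
F2 | step 11 | methyl 2,3,4-tris(tert-butyldimethylsilyloxy)-5-[(2E,6E)-3,7,11-trimethyl-5-(phenylsulfonyl)dodeca-2,6,10-trien-1-yl]benzoate | COC(=O)c1cc(C/C=C(\C)CC(/C=C(\C)CCC=C(C)C)S(=O)(=O)c2ccccc2)c(O[Si](C)(C)C(C)(C)C)c(O[Si](C)(C)C(C)(C)C)c1O[Si](C)(C)C(C)(C)C
F3 | step 11 | methyl 2,3,4-tris(tert-butyldimethylsilyloxy)-5-[(2E,6E)-3,7,11-trimethyldodeca-2,6,10-trien-1-yl]benzoate | COC(=O)c1cc(C/C=C(\C)CC/C=C(\C)CCC=C(C)C)c(O[Si](C)(C)C(C)(C)C)c(O[Si](C)(C)C(C)(C)C)c1O[Si](C)(C)C(C)(C)C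
F4 | step 5 | methyl 5-bromo-2,3,4-trihydroxybenzoate | COC(=O)c1cc(Br)c(O)c(O)c1O
F5 | step 5 | methyl 5-bromo-2,3,4-tris(tert-butyldimethylsilyloxy)benzoate | COC(=O)c1cc(Br)c(O[Si](C)(C)C(C)(C)C)c(O[Si](C)(C)C(C)(C)C)c1O[Si](C)(C)C(C)(C)C
F6 | step 10 | methyl 2,3,4-tris(tert-butyldimethylsilyloxy)-5-{(2E,6R)-6-hydroxy-3-methyl-6-[(1S)-1,2,2-trimethylcyclopentyl]hex-2-en-1-yl}benzoate | C[C@]1([C@H](O)CC/C(C)=C/Cc2cc(C(=O)OC)c(O[Si](C)(C)C(C)(C)C)c(O[Si](C)(C)C(C)(C)C)c2O[Si](C)(C)C(C)(C)C)CCCC1(C)C
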